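**Target 22** is epimesquitol-(4β→6)-epioritin-4α-ol: upper unit (2R,3R,4S), 2,3-cis-3,4-trans; lower unit (2R,3R,4R), all-cis.

**Retrosynthetic overview**
1. 22 ⇐ heptabenzyl triacetate 20 ⇐ interflavan C4–C6 bond: silver-promoted coupling of upper 4-thioether 19 with lower all-cis diacetate 11; the 3-acetate of 19 steers attack to the β face (3,4-trans).
2. 11 and 19 ⇐ 2,4-cis 4-substituted flavan-3-ones (hydride enters anti to both substituents) ⇐ α-nitro epoxides ⇐ (2R)-2-aryl-3-nitro-2H-chromenes 7 and 15.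
3. Key disconnection: C3–C4 of each pyran ring. The nitronate carbon acts as a masked acyl anion (C3 later becomes C=O) and adds to the aldehyde carbon C4 in an enantioselective oxa-Michael/nitro-aldol domino of salicylaldehyde 2 with nitrostyrene 5 or 13.
4. Ring order: rings A and B are bought; ring C of each unit is closed in the domino step (O1–C2, then C3–C4); the two flavans are joined last.

Assumption: flavan numbering (O1, C2, C3, C4; rings A, B, C) is used for every chromane intermediate, and the aminocatalyst enantiomer used is the one that delivers 2R (both are made from proline).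

**Step 1**
Reactants: 1 2,3,4-trihydroxybenzaldehyde
Product: 2 3,4-bis(benzyloxy)-2-hydroxybenzaldehyde
Conditions: BnBr (2.05 equiv), K2CO3 (2.1 equiv), DMF, 0 °C to rt
Reagents that add atoms: benzyl bromide, BrCc1ccccc1
Why: Williamson etherification; the 4-OH and 3-OH are alkylated while the 2-OH, locked in a hydrogen bond to the aldehyde, is the poorest nucleophile and stays free for ring closure.

**Step 2**
Reactants: 3 4-(benzyloxy)benzaldehyde; 4 nitromethane
Product: 5 (E)-1-(benzyloxy)-4-(2-nitroethenyl)benzene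
Conditions: NH4OAc, AcOH, 100 °C
Reagents that add atoms: none
Why: Henry (nitro-aldol) condensation with in-situ dehydration gives the thermodynamically favoured E-nitroalkene.

**Step 3 (key step)**
Reactants: 2 3,4-bis(benzyloxy)-2-hydroxybenzaldehyde; 5 (E)-1-(benzyloxy)-4-(2-nitroethenyl)benzene
Product: 7 (2R)-7,8-bis(benzyloxy)-2-[4-(benzyloxy)phenyl]-3-nitro-2H-chromene, via oxa-Michael adduct 6 (not isolated)
Conditions: (S)-1-methyl-2-[(pyrrolidin-2-ylmethyl)sulfanyl]-1H-imidazole (20 mol%), salicylic acid (20 mol%), DMSO, 25 °C; recrystallise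
Reagents that add atoms: none
Why: Organocatalytic domino oxa-Michael/intramolecular nitro-aldol (Henry)/elimination: the phenol adds reversibly to the nitroalkene to give 6, whose nitronate carbon (a masked acyl anion, since it becomes the C3 carbonyl in step 5) attacks the catalyst-bound iminium of the aldehyde carbon C4, so two carbons that are both electrophilic at the carbonyl level are joined; because the oxa-Michael step is reversible, the chiral iminium selects the R adduct in the ring-closing C–C bond formation (dynamic kinetic resolution) and thereby sets C2, about 90% ee being expected for this reaction class and raised by recrystallisation.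

**Step 4**
Reactants: 7 (2R)-7,8-bis(benzyloxy)-2-[4-(benzyloxy)phenyl]-3-nitro-2H-chromene
Product: 8 (2R,3S,4S)-7,8-bis(benzyloxy)-2-[4-(benzyloxy)phenyl]-3,4-epoxy-3-nitrochromane (epoxide trans to the 2-aryl group)
Conditions: t-BuOOH (1.5 equiv), n-BuLi (1.3 equiv), THF, −78 to −40 °C
Reagents that add atoms: tert-butyl hydroperoxide, CC(C)(C)OO
Why: Nucleophilic (Weitz–Scheffer-type) epoxidation of the nitroalkene: t-BuOO– adds to C4 on the face opposite the pseudo-axial 2-aryl group and the nitronate closes onto oxygen, so the epoxide is trans to the aryl group.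

**Step 5**
Reactants: 8 (2R,3S,4S)-7,8-bis(benzyloxy)-2-[4-(benzyloxy)phenyl]-3,4-epoxy-3-nitrochromane
Product: 9 (2R,4R)-4-acetoxy-7,8-bis(benzyloxy)-2-[4-(benzyloxy)phenyl]chroman-3-one (2,4-cis)
Conditions: CsOAc (1.5 equiv), AcOH (0.5 equiv), DMF, −20 to 0 °C
Reagents that add atoms: cesium acetate, [Cs+].CC([O-])=O
Why: Proposed new method: the α-nitro epoxide is an α-keto-cation equivalent of the flavan-3-one, so acetate should attack benzylic C4 in SN2 fashion with inversion (acetate cis to the 2-aryl group; the electron-poor C3 disfavours ionisation) and the resulting α-nitro alkoxide expels nitrite to unveil the C3 ketone, the closest known reactions being openings of α-nitro epoxides by thiols, amines and halides to give α-substituted ketones.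

**Step 6**
Reactants: 9 (2R,4R)-4-acetoxy-7,8-bis(benzyloxy)-2-[4-(benzyloxy)phenyl]chroman-3-one
Product: 11 (2R,3S,4R)-3,4-diacetoxy-7,8-bis(benzyloxy)-2-[4-(benzyloxy)phenyl]chromane (all-cis), via lithium alkoxide of hydroxy acetate 10 (not isolated)
Conditions: LiBH(s-Bu)3 (1.2 equiv), THF, −78 °C; then Ac2O (4 equiv), 4-(dimethylamino)pyridine (0.2 equiv), −78 to 0 °C
Reagents that add atoms: acetic anhydride, CC(=O)OC(C)=O
Why: Substrate-controlled reduction by a bulky hydride from the face opposite both the 2-aryl and the 4-acetoxy group (the sense known for flavan-3-one to 2,3-cis-flavan-3-ol reductions) gives the all-cis 3-alkoxide, which is acetylated in the same flask, so any 4-to-3 acetyl shift is harmless.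

**Step 7**
Reactants: 12 3,4-bis(benzyloxy)benzaldehyde; 4 nitromethane
Product: 13 (E)-1,2-bis(benzyloxy)-4-(2-nitroethenyl)benzene
Conditions: NH4OAc, AcOH, 100 °C
Reagents that add atoms: none
Why: Henry condensation with dehydration to the E-nitroalkene.

**Step 8 (key step, upper unit)**
Reactants: 2 3,4-bis(benzyloxy)-2-hydroxybenzaldehyde; 13 (E)-1,2-bis(benzyloxy)-4-(2-nitroethenyl)benzene
Product: 15 (2R)-7,8-bis(benzyloxy)-2-[3,4-bis(benzyloxy)phenyl]-3-nitro-2H-chromene, via oxa-Michael adduct 14 (not isolated)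
Conditions: (S)-1-methyl-2-[(pyrrolidin-2-ylmethyl)sulfanyl]-1H-imidazole (20 mol%), salicylic acid (20 mol%), DMSO, 25 °C; recrystallise
Reagents that add atoms: none
Why: Same domino oxa-Michael/nitro-aldol/elimination as step 3, the nitronate (masked C3 acyl anion) closing ring C onto the aldehyde carbon C4 under catalyst control to set C2 as R.

**Step 9**
Reactants: 15 (2R)-7,8-bis(benzyloxy)-2-[3,4-bis(benzyloxy)phenyl]-3-nitro-2H-chromene
Product: 16 (2R,3S,4S)-7,8-bis(benzyloxy)-2-[3,4-bis(benzyloxy)phenyl]-3,4-epoxy-3-nitrochromane (epoxide trans to the 2-aryl group)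
Conditions: t-BuOOH (1.5 equiv), n-BuLi (1.3 equiv), THF, −78 to −40 °C
Reagents that add atoms: tert-butyl hydroperoxide, CC(C)(C)OO
Why: Nucleophilic epoxidation of the nitroalkene anti to the pseudo-axial 2-aryl group, as in step 4.

**Step 10**
Reactants: 16 (2R,3S,4S)-7,8-bis(benzyloxy)-2-[3,4-bis(benzyloxy)phenyl]-3,4-epoxy-3-nitrochromane
Product: 17 (2R,4R)-4-(benzylsulfanyl)-7,8-bis(benzyloxy)-2-[3,4-bis(benzyloxy)phenyl]chroman-3-one (2,4-cis)
Conditions: PhCH2SH (1.1 equiv), Et3N (1.2 equiv), CH2Cl2, −20 °C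
Reagents that add atoms: phenylmethanethiol, SCc1ccccc1
Why: Known opening of α-nitro epoxides by thiols to α-sulfanyl ketones: sulfur attacks benzylic C4 with inversion (cis to the 2-aryl group) and nitrite is lost from C3, low temperature protecting the two enolisable α-centres.

**Step 11**
Reactants: 17 (2R,4R)-4-(benzylsulfanyl)-7,8-bis(benzyloxy)-2-[3,4-bis(benzyloxy)phenyl]chroman-3-one
Product: 19 (2R,3S,4R)-3-acetoxy-4-(benzylsulfanyl)-7,8-bis(benzyloxy)-2-[3,4-bis(benzyloxy)phenyl]chromane (all-cis), via lithium alkoxide of hydroxy thioether 18 (not isolated)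
Conditions: LiBH(s-Bu)3 (1.2 equiv), THF, −78 °C; then Ac2O (3 equiv), 4-(dimethylamino)pyridine (0.2 equiv), −78 to 0 °C; non-oxidative work-up
Reagents that add atoms: acetic anhydride, CC(=O)OC(C)=O
Why: Bulky-hydride reduction anti to the cis 2-aryl and 4-sulfanyl groups sets the 2,3-cis alcohol (as in step 6), and in-flask acetylation installs the participating 3-acetate and removes the last free hydroxyl.

**Step 12**
Reactants: 19 (2R,3S,4R)-3-acetoxy-4-(benzylsulfanyl)-7,8-bis(benzyloxy)-2-[3,4-bis(benzyloxy)phenyl]chromane; 11 (2R,3S,4R)-3,4-diacetoxy-7,8-bis(benzyloxy)-2-[4-(benzyloxy)phenyl]chromane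
Product: 20 3-O-acetyl-3',4',7,8-tetra-O-benzylepimesquitol-(4β→6)-3,4-di-O-acetyl-4',7,8-tri-O-benzylepioritin-4α-ol
Conditions: AgBF4 (2.5 equiv), 2,6-di-tert-butyl-4-methylpyridine (1.5 equiv), 4 Å MS, CH2Cl2, −40 to 0 °C; 11 in excess (4 equiv, recovered)
Reagents that add atoms: none
Why: Thiophilic silver ionises the C4–S bond to the para-benzyloxy-stabilised benzylic cation, which the 3-acetate captures as a cis-fused acetoxonium ion on the α face, so Friedel–Crafts attack by C6 of 11 (para to O1 and ortho to the 7-benzyloxy group, C5 being peri-hindered) comes from the β face and gives the 3,4-trans 4β→6 bond, as in silver-promoted couplings of 4-sulfanylflavan-3-ols; 11 has no free hydroxyl and its acetates are not activated by silver.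

**Step 13**
Reactants: 20 3-O-acetyl-3',4',7,8-tetra-O-benzylepimesquitol-(4β→6)-3,4-di-O-acetyl-4',7,8-tri-O-benzylepioritin-4α-ol
Product: 22 epimesquitol-(4β→6)-epioritin-4α-ol (target), via heptabenzyl triol 21 (not isolated)
Conditions: K2CO3 (0.3 equiv), MeOH–THF, 0 °C to rt; AcOH to neutral; then H2 (1 atm), Pd(OH)2/C, THF–MeOH, rt; filter under argon, lyophilise
Reagents that add atoms: none
Why: Zemplén-type transesterification removes the three acetates while all phenols are still protected, then neutral hydrogenolysis cleaves the seven aryl benzyl ethers much faster than the benzylic C4–OH or the C4–C6 bond, and no stereocentre is touched.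

**Compound list**
1 | 2,3,4-trihydroxybenzaldehyde | O=Cc1ccc(O)c(O)c1O | starting material
2 | 3,4-bis(benzyloxy)-2-hydroxybenzaldehyde | O=Cc1ccc(OCc2ccccc2)c(OCc2ccccc2)c1O | intermediate
3 | 4-(benzyloxy)benzaldehyde | O=Cc1ccc(OCc2ccccc2)cc1 | starting material
4 | nitromethane | C[N+](=O)[O-] | starting material
5 | (E)-1-(benzyloxy)-4-(2-nitroethenyl)benzene | [O-][N+](=O)/C=C/c1ccc(OCc2ccccc2)cc1 | intermediate
6 | 3,4-bis(benzyloxy)-2-{(1R)-1-[4-(benzyloxy)phenyl]-2-nitroethoxy}benzaldehyde | O=Cc1ccc(OCc2ccccc2)c(OCc2ccccc2)c1O[C@@H](C[N+](=O)[O-])c1ccc(OCc2ccccc2)cc1 | intermediate (not isolated)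
7 | (2R)-7,8-bis(benzyloxy)-2-[4-(benzyloxy)phenyl]-3-nitro-2H-chromene | O(Cc1ccccc1)c1ccc(cc1)[C@H]1Oc2c(ccc(OCc3ccccc3)c2OCc2ccccc2)C=C1[N+](=O)[O-] | intermediate
8 | (2R,3S,4S)-7,8-bis(benzyloxy)-2-[4-(benzyloxy)phenyl]-3,4-epoxy-3-nitrochromane | O(Cc1ccccc1)c1ccc(cc1)[C@H]1Oc2c(ccc(OCc3ccccc3)c2OCc2ccccc2)[C@@H]2O[C@]12[N+](=O)[O-] | intermediate
9 | (2R,4R)-4-acetoxy-7,8-bis(benzyloxy)-2-[4-(benzyloxy)phenyl]chroman-3-one | O(Cc1ccccc1)c1ccc(cc1)[C@H]1Oc2c(ccc(OCc3ccccc3)c2OCc2ccccc2)[C@@H](OC(C)=O)C1=O | intermediate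
10 | (2R,3S,4R)-4-acetoxy-7,8-bis(benzyloxy)-2-[4-(benzyloxy)phenyl]chroman-3-ol (formed as lithium alkoxide) | O(Cc1ccccc1)c1ccc(cc1)[C@H]1Oc2c(ccc(OCc3ccccc3)c2OCc2ccccc2)[C@@H](OC(C)=O)[C@H]1O | intermediate (not isolated)
11 | (2R,3S,4R)-3,4-diacetoxy-7,8-bis(benzyloxy)-2-[4-(benzyloxy)phenyl]chromane | O(Cc1ccccc1)c1ccc(cc1)[C@H]1Oc2c(ccc(OCc3ccccc3)c2OCc2ccccc2)[C@@H](OC(C)=O)[C@H]1OC(C)=O | intermediate
12 | 3,4-bis(benzyloxy)benzaldehyde | O=Cc1ccc(OCc2ccccc2)c(OCc2ccccc2)c1 | starting material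
13 | (E)-1,2-bis(benzyloxy)-4-(2-nitroethenyl)benzene | [O-][N+](=O)/C=C/c1ccc(OCc2ccccc2)c(OCc2ccccc2)c1 | intermediate
14 | 3,4-bis(benzyloxy)-2-{(1R)-1-[3,4-bis(benzyloxy)phenyl]-2-nitroethoxy}benzaldehyde | O=Cc1ccc(OCc2ccccc2)c(OCc2ccccc2)c1O[C@@H](C[N+](=O)[O-])c1ccc(OCc2ccccc2)c(OCc2ccccc2)c1 | intermediate (not isolated)
15 | (2R)-7,8-bis(benzyloxy)-2-[3,4-bis(benzyloxy)phenyl]-3-nitro-2H-chromene | O(Cc1ccccc1)c1ccc(cc1OCc1ccccc1)[C@H]1Oc2c(ccc(OCc3ccccc3)c2OCc2ccccc2)C=C1[N+](=O)[O-] | intermediate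
16 | (2R,3S,4S)-7,8-bis(benzyloxy)-2-[3,4-bis(benzyloxy)phenyl]-3,4-epoxy-3-nitrochromane | O(Cc1ccccc1)c1ccc(cc1OCc1ccccc1)[C@H]1Oc2c(ccc(OCc3ccccc3)c2OCc2ccccc2)[C@@H]2O[C@]12[N+](=O)[O-] | intermediate
17 | (2R,4R)-4-(benzylsulfanyl)-7,8-bis(benzyloxy)-2-[3,4-bis(benzyloxy)phenyl]chroman-3-one | O(Cc1ccccc1)c1ccc(cc1OCc1ccccc1)[C@H]1Oc2c(ccc(OCc3ccccc3)c2OCc2ccccc2)[C@@H](SCc2ccccc2)C1=O | intermediate
18 | (2R,3S,4R)-4-(benzylsulfanyl)-7,8-bis(benzyloxy)-2-[3,4-bis(benzyloxy)phenyl]chroman-3-ol (formed as lithium alkoxide) | O(Cc1ccccc1)c1ccc(cc1OCc1ccccc1)[C@H]1Oc2c(ccc(OCc3ccccc3)c2OCc2ccccc2)[C@@H](SCc2ccccc2)[C@H]1O | intermediate (not isolated)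
19 | (2R,3S,4R)-3-acetoxy-4-(benzylsulfanyl)-7,8-bis(benzyloxy)-2-[3,4-bis(benzyloxy)phenyl]chromane | O(Cc1ccccc1)c1ccc(cc1OCc1ccccc1)[C@H]1Oc2c(ccc(OCc3ccccc3)c2OCc2ccccc2)[C@@H](SCc2ccccc2)[C@H]1OC(C)=O | intermediate
20 | 3-O-acetyl-3',4',7,8-tetra-O-benzylepimesquitol-(4β→6)-3,4-di-O-acetyl-4',7,8-tri-O-benzylepioritin-4α-ol (upper 2R,3R,4R by CIP for the benzyl ether; lower 2R,3S,4R) | C(c1ccccc1)Oc1ccc(cc1)[C@H]1Oc2c(cc([C@H]3c4ccc(OCc5ccccc5)c(OCc5ccccc5)c4O[C@H](c4ccc(OCc5ccccc5)c(OCc5ccccc5)c4)[C@@H]3OC(C)=O)c(OCc3ccccc3)c2OCc2ccccc2)[C@@H](OC(C)=O)[C@H]1OC(C)=O | intermediate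
21 | 3',4',7,8-tetra-O-benzylepimesquitol-(4β→6)-4',7,8-tri-O-benzylepioritin-4α-ol | C(c1ccccc1)Oc1ccc(cc1)[C@H]1Oc2c(cc([C@H]3c4ccc(OCc5ccccc5)c(OCc5ccccc5)c4O[C@H](c4ccc(OCc5ccccc5)c(OCc5ccccc5)c4)[C@@H]3O)c(OCc3ccccc3)c2OCc2ccccc2)[C@@H](O)[C@H]1O | intermediate (not isolated)
22 | epimesquitol-(4β→6)-epioritin-4α-ol | Oc1ccc([C@H]2Oc3c(cc([C@H]4c5ccc(O)c(O)c5O[C@H](c5ccc(O)c(O)c5)[C@@H]4O)c(O)c3O)[C@@H](O)[C@H]2O)cc1 | target

**Total step count:** 13. **Longest linear sequence:** 7 (steps 1, 3, 4, 5, 6, 12, 13, or equally 1, 8, 9, 10, 11, 12, 13).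

**Three steps most likely to fail**

Step 12 (interflavan coupling). The trialkoxy ring A of 11 is only a modest nucleophile, so self-condensation of 19 may compete. The fallback sets out from 19 and 2 and changes the order of events. The same silver activation is run with the free phenol 2 (6 equiv, cheap), whose C5, para to the phenolic OH, is far more nucleophilic; this gives 5-[3-O-acetyl-3',4',7,8-tetra-O-benzylepimesquitol-4β-yl]-3,4-bis(benzyloxy)-2-hydroxybenzaldehyde F6. The lower ring C is then built on this aldehyde by the chemistry of steps 3 to 6. Domino reaction with 5 under the same aminocatalyst gives the dimeric nitrochromene F7. Epoxidation with t-BuOOLi at −78 °C gives the dimeric nitro epoxide F8. CsOAc opening gives the dimeric 4-acetoxy-3-ketone F9. LiBH(s-Bu)3 followed by Ac2O rejoins the route at 20.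

Step 5 (acetate opening with inversion). If acetate is too sluggish, or partial ionisation erodes the 2,4-cis configuration, the fallback sets out from 8 and uses sulfur in place of oxygen. PhCH2SH/Et3N gives (2R,4R)-4-(benzylsulfanyl)-7,8-bis(benzyloxy)-2-[4-(benzyloxy)phenyl]chroman-3-one F3. LiBH(s-Bu)3 then Ac2O gives the all-cis 3-acetoxy-4-(benzylsulfanyl)chromane F4. AgBF4 in wet MeCN ionises C4; the 3-acetate closes from its own face to the cis-fused acetoxonium ion, and water opens it at the dioxolenium carbon (Woodward-type cis-hydroxylation logic). This gives the all-cis 3-acetoxy-4-hydroxychromane F5, partly as its acetyl-shifted isomer 10. Ac2O/pyridine converts both into 11, where the route is rejoined.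

Step 3 (and its twin, step 8; enantioselectivity of the domino on these electron-rich partners). The fallback sets out from 2 and 5 and replaces asymmetric induction by resolution. Achiral 1,4-diazabicyclo[2.2.2]octane (MeCN, 60 °C) gives racemic 7,8-bis(benzyloxy)-2-[4-(benzyloxy)phenyl]-3-nitro-2H-chromene F1 in the robust racemic domino. Preparative chromatography on amylose tris(3,5-dimethylphenylcarbamate) then delivers 7 and the (2S)-enantiomer F2. F2 is warmed with the same amine, which should re-racemise it to F1 by reversible conjugate addition and ring opening, and is recycled. The route is rejoined at 7; the same remedy serves 15.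

**Further compounds**
F1 | step 3 | racemic 7,8-bis(benzyloxy)-2-[4-(benzyloxy)phenyl]-3-nitro-2H-chromene | O(Cc1ccccc1)c1ccc(cc1)C1Oc2c(ccc(OCc3ccccc3)c2OCc2ccccc2)C=C1[N+](=O)[O-]
F2 | step 3 | (2S)-7,8-bis(benzyloxy)-2-[4-(benzyloxy)phenyl]-3-nitro-2H-chromene | O(Cc1ccccc1)c1ccc(cc1)[C@@H]1Oc2c(ccc(OCc3ccccc3)c2OCc2ccccc2)C=C1[N+](=O)[O-]
F3 | step 5 | (2R,4R)-4-(benzylsulfanyl)-7,8-bis(benzyloxy)-2-[4-(benzyloxy)phenyl]chroman-3-one | O(Cc1ccccc1)c1ccc(cc1)[C@H]1Oc2c(ccc(OCc3ccccc3)c2OCc2ccccc2)[C@@H](SCc2ccccc2)C1=O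
F4 | step 5 | (2R,3S,4R)-3-acetoxy-4-(benzylsulfanyl)-7,8-bis(benzyloxy)-2-[4-(benzyloxy)phenyl]chromane | O(Cc1ccccc1)c1ccc(cc1)[C@H]1Oc2c(ccc(OCc3ccccc3)c2OCc2ccccc2)[C@@H](SCc2ccccc2)[C@H]1OC(C)=O
F5 | step 5 | (2R,3R,4R)-3-acetoxy-7,8-bis(benzyloxy)-2-[4-(benzyloxy)phenyl]chroman-4-ol | O(Cc1ccccc1)c1ccc(cc1)[C@H]1Oc2c(ccc(OCc3ccccc3)c2OCc2ccccc2)[C@@H](O)[C@H]1OC(C)=O
F6 | step 12 | 5-[3-O-acetyl-3',4',7,8-tetra-O-benzylepimesquitol-4β-yl]-3,4-bis(benzyloxy)-2-hydroxybenzaldehyde | O=Cc1cc([C@H]3c4ccc(OCc5ccccc5)c(OCc5ccccc5)c4O[C@H](c4ccc(OCc5ccccc5)c(OCc5ccccc5)c4)[C@@H]3OC(C)=O)c(OCc2ccccc2)c(OCc2ccccc2)c1O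
F7 | step 12 | (2R)-6-[3-O-acetyl-3',4',7,8-tetra-O-benzylepimesquitol-4β-yl]-7,8-bis(benzyloxy)-2-[4-(benzyloxy)phenyl]-3-nitro-2H-chromene | C(c1ccccc1)Oc1ccc(cc1)[C@H]1Oc2c(cc([C@H]3c4ccc(OCc5ccccc5)c(OCc5ccccc5)c4O[C@H](c4ccc(OCc5ccccc5)c(OCc5ccccc5)c4)[C@@H]3OC(C)=O)c(OCc3ccccc3)c2OCc2ccccc2)C=C1[N+](=O)[O-]
F8 | step 12 | (2R,3S,4S)-6-[3-O-acetyl-3',4',7,8-tetra-O-benzylepimesquitol-4β-yl]-7,8-bis(benzyloxy)-2-[4-(benzyloxy)phenyl]-3,4-epoxy-3-nitrochromane | C(c1ccccc1)Oc1ccc(cc1)[C@H]1Oc2c(cc([C@H]3c4ccc(OCc5ccccc5)c(OCc5ccccc5)c4O[C@H](c4ccc(OCc5ccccc5)c(OCc5ccccc5)c4)[C@@H]3OC(C)=O)c(OCc3ccccc3)c2OCc2ccccc2)[C@@H]2O[C@]12[N+](=O)[O-]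
F9 | step 12 | (2R,4R)-4-acetoxy-6-[3-O-acetyl-3',4',7,8-tetra-O-benzylepimesquitol-4β-yl]-7,8-bis(benzyloxy)-2-[4-(benzyloxy)phenyl]chroman-3-one | C(c1ccccc1)Oc1ccc(cc1)[C@H]1Oc2c(cc([C@H]3c4ccc(OCc5ccccc5)c(OCc5ccccc5)c4O[C@H](c4ccc(OCc5ccccc5)c(OCc5ccccc5)c4)[C@@H]3OC(C)=O)c(OCc3ccccc3)c2OCc2ccccc2)[C@@H](OC(C)=O)C1=O
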